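**Retrosynthesis**
- The flavone C2–C1′ bond is formed last by a radical arylation: a nucleophilic aryl radical from a boronic acid adds to C2 of 5,7-di-O-benzylchromone.
- The aryl radical precursor already carries the threo (7″S,8″S) aryl-glyceryl ether. Both stereocentres come from one Evans syn-aldol of an aryloxyacetyl imide with 4-benzyloxybenzaldehyde, followed by reductive removal of the auxiliary.
- The aryloxyacetyl imide comes from Williamson alkylation of 4-bromo-2,6-dimethoxyphenol, which is built from 4-bromophenol by diiodination and Cu-methoxylation.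
- Ring order: the A ring (resorcinol, then Ir-borylation/oxidation and acylation) and the pyranone C ring (DMF-DMA cyclisation) are built first. The B ring is built separately, and the A/C and B fragments are joined by the radical step.

Assumption: the oxazolidinone is a recoverable chiral auxiliary used as a reagent. The (R)-auxiliary gives (7″S,8″S), derived from Evans syn-aldol (2S,3S) precedent for the (S)-auxiliary.

**Route**

Step 1
Reactants: 1 resorcinol
Product: 2 1,3-bis(benzyloxy)benzene
Conditions: BnBr, K2CO3, acetone, reflux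
Reagents that add atoms: benzyl bromide, BrCc1ccccc1
Why: Double Williamson O-benzylation protects both phenols so the arene can be C–H borylated.

Step 2
Reactants: 2
Product: 3 3,5-bis(benzyloxy)phenol
Conditions: (i) B2pin2, [Ir(OMe)(cod)]2, dtbpy, THF, 80 °C; (ii) Oxone, acetone/H2O, rt (one pot)
Reagents that add atoms: Oxone (source of the new O), O=S(=O)([O-])OO.[K+]
Why: Sterically controlled Ir-catalysed C–H borylation of a 1,3-disubstituted arene occurs only at C5, and oxidation of the C–B bond gives the phloroglucinol oxygenation pattern.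

Step 3
Reactants: 3; 4 acetic acid
Product: 5 1-[4,6-bis(benzyloxy)-2-hydroxyphenyl]ethan-1-one
Conditions: BF3·OEt2, neat AcOH, 70 °C
Reagents that add atoms: none
Why: BF3-mediated Nencki/Friedel–Crafts acylation goes ortho to the free OH, where the product is stabilised by a chelated OH···O=C hydrogen bond.

Step 4
Reactants: 5; 6 DMF-DMA
Product: 7 5,7-bis(benzyloxy)-4H-chromen-4-one
Conditions: DMF-DMA, PhMe, 110 °C; then 2 M HCl, EtOH, 60 °C
Reagents that add atoms: none
Why: The enaminone from the methyl ketone undergoes acid-mediated oxa-cyclisation to the 2-unsubstituted chromone, forming the pyranone (C) ring.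

Step 5
Reactants: 8 4-bromophenol
Product: 9 4-bromo-2,6-diiodophenol
Conditions: ICl (2.2 equiv), CH2Cl2/AcOH, 0 °C to rt
Reagents that add atoms: iodine monochloride, ICl
Why: Electrophilic iodination occurs at both ortho positions because the para position is blocked.

Step 6
Reactants: 9
Product: 10 4-bromo-2,6-dimethoxyphenol
Conditions: NaOMe (6 equiv), CuI (20 mol %), MeOH/DMF, 110 °C
Reagents that add atoms: sodium methoxide, [Na+].[O-]C
Why: In the Ullmann-type Cu-catalysed methoxylation, the ortho C–I bonds react much faster than the para C–Br bond.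

Step 7
Reactants: 11 chloroacetyl chloride
Product: 12 (R)-4-benzyl-3-(chloroacetyl)oxazolidin-2-one
Conditions: (R)-4-benzyloxazolidin-2-one, n-BuLi, THF, −78 °C; then ClCH2COCl
Reagents that add atoms: (R)-4-benzyloxazolidin-2-one (chiral auxiliary), O=C1N[C@H](Cc2ccccc2)CO1
Why: Evans N-acylation of the lithiated oxazolidinone gives the imide that will carry the stereocontrol.

Step 8
Reactants: 12; 10
Product: 13 (R)-4-benzyl-3-[2-(4-bromo-2,6-dimethoxyphenoxy)acetyl]oxazolidin-2-one
Conditions: K2CO3, KI (cat.), DMF, 50 °C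
Reagents that add atoms: none
Why: Williamson SN2 of the phenoxide on the primary α-chloro imide forms the aryl ether C–O bond at an unhindered CH2 (no stereocentre yet).

Step 9
Reactants: 8 4-bromophenol
Product: 14 1-(benzyloxy)-4-bromobenzene
Conditions: BnBr, K2CO3, acetone, reflux
Reagents that add atoms: benzyl bromide, BrCc1ccccc1
Why: O-Benzylation protects the p-hydroxyphenyl oxygen.

Step 10
Reactants: 14
Product: 15 4-(benzyloxy)benzaldehyde
Conditions: n-BuLi, THF, −78 °C; then DMF
Reagents that add atoms: N,N-dimethylformamide (supplies CHO), CN(C)C=O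
Why: Br–Li exchange followed by formylation.

Step 11
Reactants: 13; 15
Product: 16 (R)-4-benzyl-3-[(2R,3S)-3-(4-benzyloxyphenyl)-2-(4-bromo-2,6-dimethoxyphenoxy)-3-hydroxypropanoyl]oxazolidin-2-one
Conditions: Bu2BOTf, iPr2NEt, CH2Cl2, −78 to 0 °C; then 15; then H2O2, pH 7 buffer/MeOH
Reagents that add atoms: none (boron is removed in the oxidative work-up)
Why: The Z-boron enolate reacts through a Zimmerman–Traxler chair, and the (R)-benzyl auxiliary sets the face, giving the syn (= threo) aldol that becomes (7″S,8″S); this extends the Evans glycolate aldol to an aryloxy donor.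

Step 12
Reactants: 16
Product: 17 (1S,2S)-1-[4-(benzyloxy)phenyl]-2-(4-bromo-2,6-dimethoxyphenoxy)propane-1,3-diol
Conditions: LiBH4, MeOH (2 equiv), THF, 0 °C
Reagents that add atoms: none (the auxiliary is released and recovered)
Why: Reductive cleavage of the imide gives the primary alcohol without touching either stereocentre.

Step 13
Reactants: 17
Product: 18 [4-{[(1S,2S)-1-(4-benzyloxyphenyl)-1,3-dihydroxypropan-2-yl]oxy}-3,5-dimethoxyphenyl]boronic acid
Conditions: B2(OH)4, XPhos-Pd-G2 (2 mol %), XPhos, KOAc, EtOH, 80 °C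
Reagents that add atoms: tetrahydroxydiboron, OB(O)B(O)O
Why: Miyaura borylation converts the aryl bromide to the boronic acid, which serves as the aryl-radical precursor.

Step 14
Reactants: 18 (1 equiv); 7 (3 equiv)
Product: 19 5,7-bis(benzyloxy)-2-{4-[(1S,2S)-1-(4-benzyloxyphenyl)-1,3-dihydroxypropan-2-yloxy]-3,5-dimethoxyphenyl}-4H-chromen-4-one
Conditions: AgNO3 (20 mol %), K2S2O8 (2.5 equiv), Na2HPO4 (2 equiv), MeCN/H2O 3:1, 40 °C
Reagents that add atoms: none
Why: Proposed new method: Ag(II)/SO4•− oxidises the boronate to the electron-rich, nucleophilic 4-alkoxy-3,5-dimethoxyphenyl radical. This radical adds Giese-style to C2, the electron-poor β-carbon of the chromone enone, giving a stabilised α-keto C3 radical. Oxidation and loss of H+ then re-aromatise the pyranone to the flavone, forming the C2–C1′ bond. The closest known reactions are Minisci/Baran-type arylation with boronic acids and radical C2-alkylation of chromones; the stereocentres are remote from the radical and are not touched.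

Step 15
Reactants: 19
Product: 20 target, (−)-(7″S,8″S)-4″,5,7-trihydroxy-3′,5′-dimethoxy-4′,8″-oxyflavonolignan-7″,9″-diol
Conditions: H2 (1 atm), 10 % Pd/C, EtOAc/MeOH, rt, short reaction time
Reagents that add atoms: none
Why: Hydrogenolysis removes the three aryl benzyl ethers; the benzylic alcohol, aryl methyl ethers and flavone C2=C3 are retained under these mild conditions.

**Compound list**

1 | resorcinol | Oc1cccc(O)c1 | starting material
2 | 1,3-bis(benzyloxy)benzene | c1ccc(COc2cccc(OCc3ccccc3)c2)cc1 | intermediate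
3 | 3,5-bis(benzyloxy)phenol | Oc1cc(OCc2ccccc2)cc(OCc2ccccc2)c1 | intermediate
4 | acetic acid | CC(=O)O | starting material
5 | 1-[4,6-bis(benzyloxy)-2-hydroxyphenyl]ethan-1-one | CC(=O)c1c(O)cc(OCc2ccccc2)cc1OCc1ccccc1 | intermediate
6 | N,N-dimethylformamide dimethyl acetal | CN(C)C(OC)OC | starting material
7 | 5,7-bis(benzyloxy)-4H-chromen-4-one | O=c1ccoc2cc(OCc3ccccc3)cc(OCc3ccccc3)c12 | intermediate
8 | 4-bromophenol | Oc1ccc(Br)cc1 | starting material
9 | 4-bromo-2,6-diiodophenol | Oc1c(I)cc(Br)cc1I | intermediate
10 | 4-bromo-2,6-dimethoxyphenol | COc1cc(Br)cc(OC)c1O | intermediate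
11 | chloroacetyl chloride | ClCC(=O)Cl | starting material
12 | (R)-4-benzyl-3-(chloroacetyl)oxazolidin-2-one | O=C(CCl)N1[C@H](Cc2ccccc2)COC1=O | intermediate
13 | (R)-4-benzyl-3-[2-(4-bromo-2,6-dimethoxyphenoxy)acetyl]oxazolidin-2-one | O=C(COc1c(OC)cc(Br)cc1OC)N1[C@H](Cc2ccccc2)COC1=O | intermediate
14 | 1-(benzyloxy)-4-bromobenzene | Brc1ccc(OCc2ccccc2)cc1 | intermediate
15 | 4-(benzyloxy)benzaldehyde | O=Cc1ccc(OCc2ccccc2)cc1 | intermediate
16 | syn-aldol imide, (2R,3S) | COc1cc(Br)cc(OC)c1O[C@@H](C(=O)N1[C@H](Cc2ccccc2)COC1=O)[C@@H](O)c1ccc(OCc2ccccc2)cc1 | intermediate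
17 | (1S,2S)-1-[4-(benzyloxy)phenyl]-2-(4-bromo-2,6-dimethoxyphenoxy)propane-1,3-diol | COc1cc(Br)cc(OC)c1O[C@@H](CO)[C@@H](O)c1ccc(OCc2ccccc2)cc1 | intermediate
18 | arylboronic acid of 17 | COc1cc(B(O)O)cc(OC)c1O[C@@H](CO)[C@@H](O)c1ccc(OCc2ccccc2)cc1 | intermediate
19 | tri-O-benzyl flavonolignan | COc1cc(-c2cc(=O)c3c(OCc4ccccc4)cc(OCc4ccccc4)cc3o2)cc(OC)c1O[C@@H](CO)[C@@H](O)c1ccc(OCc2ccccc2)cc1 | intermediate
20 | (−)-(7″S,8″S)-4″,5,7-trihydroxy-3′,5′-dimethoxy-4′,8″-oxyflavonolignan-7″,9″-diol | COc1cc(-c2cc(=O)c3c(O)cc(O)cc3o2)cc(OC)c1O[C@@H](CO)[C@@H](O)c1ccc(O)cc1 | target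

**Totals:** 15 steps; the longest linear sequence is 8 steps (5 → 6 → 8 → 11 → 12 → 13 → 14 → 15).

**Three steps most likely to fail**
1. Step 14 (radical arylation). Aryl radicals can attack C3, or the persulfate can oxidise the benzylic alcohol or the benzyl ethers. Fallback: protect the diol as its acetonide and convert the bromide to the aldehyde. Then build the flavone by Claisen–Schmidt condensation with 5 followed by I2/DMSO cyclisation, which is ionic, not radical.
2. Step 11 (Evans aldol). The hindered 2,6-dimethoxyphenoxy donor may enolise poorly, or give low syn-selectivity. Fallback: alkylate 10 with 4-benzyloxyphenacyl bromide, hydroxymethylate with HCHO, and set both centres by Ru-catalysed dynamic-kinetic asymmetric transfer hydrogenation.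
3. Step 15 (global hydrogenolysis). It risks benzylic C–O cleavage or over-reduction of the flavone. Fallback: use allyl groups instead of benzyl for the 5-, 7- and 4″-oxygens and remove them with Pd(PPh3)4/K2CO3/MeOH. This needs re-planning steps 1–3 and 9–10.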